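## Retrosynthetic overview

1. cis‑Miyabenol C ⇐ global deprotection ⇐ Lindlar semi‑reduction of diarylalkyne 23 ⇐ Sonogashira coupling of trimer bromide 19 with alkyne 22.
2. The stilbene‑bearing dihydrobenzofuran (formed last) ⇐ epoxide arylation / 1,2‑aryl shift through a phenonium ion / O‑cyclisation between (S,S)‑epoxide 17 and bromoresorcinol bis‑silyl ether 13.
3. 17 ⇐ ent‑Shi epoxidation of protected ε‑viniferin 16 ⇐ Heck reaction of bromide 15 with styrene 4.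
4. The inner dihydrobenzofuran (formed first) ⇐ the same arylation / 1,2‑aryl shift / cyclisation between (R,R)‑resveratrol oxide 10 and 13; 10 ⇐ Shi epoxidation of stilbene 9 ⇐ Heck reaction of 8 with 4.
5. All arenes come from 4‑iodophenol and resorcinol (Ir C–H borylation/bromination); the C2 units come from vinyltrifluoroborate and ethynylmagnesium bromide.

Assumption: the target SMILES encodes (2S,3S) for the stilbene‑bearing dihydrobenzofuran and (2R,3R) for the other (both trans), and both enantiomers of the Shi ketone are treated as purchasable catalysts.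

## Route

Step 1
Reactants: 1 4‑iodophenol
Product: 2 4‑iodophenyl pivalate
Conditions: PivCl, Et3N, DMAP (cat.), CH2Cl2, 0 °C → rt
Reagents that add atoms: pivaloyl chloride, CC(C)(C)C(=O)Cl
Why: DMAP‑catalysed O‑acylation; the pivalate survives the pH 10 Shi conditions and damps the donor power of the para oxygen for the later cationic steps.

Step 2
Reactants: 2 4‑iodophenyl pivalate; 3 potassium vinyltrifluoroborate
Product: 4 4‑vinylphenyl pivalate
Conditions: PdCl2(dppf) (2 mol%), Et3N, n‑PrOH, 80 °C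
Reagents that add atoms: none
Why: Suzuki–Miyaura vinylation (Molander conditions) of an aryl iodide under amine base leaves the aryl ester intact.

Step 3
Reactants: 5 resorcinol
Product: 6 1,3‑phenylene dipivalate
Conditions: PivCl (2.2 equiv), Et3N, DMAP (cat.), CH2Cl2, 0 °C → rt
Reagents that add atoms: pivaloyl chloride, CC(C)(C)C(=O)Cl
Why: Standard double O‑acylation of a phenol.

Step 4
Reactants: 6 1,3‑phenylene dipivalate
Product: 8 5‑bromo‑1,3‑phenylene dipivalate, via arylboronate 7 (not isolated)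
Conditions: [Ir(cod)OMe]2 (1 mol%), dtbpy (2 mol%), B2pin2 (1.0 equiv), THF, 80 °C; evaporate; then CuBr2 (3 equiv), MeOH/H2O, 80 °C
Reagents that add atoms: copper(II) bromide, Br[Cu]Br; bis(pinacolato)diboron, CC1(C)OB(OC1(C)C)B1OC(C)(C)C(C)(C)O1 (boron only in 7)
Why: Sterically controlled Ir‑catalysed C–H borylation (Hartwig–Miyaura) reaches only the mutually meta C5–H, and Cu(II) bromodeboronation in the same pot gives the bromide.

Step 5
Reactants: 8 5‑bromo‑1,3‑phenylene dipivalate; 4 4‑vinylphenyl pivalate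
Product: 9 (E)‑resveratrol tripivalate
Conditions: Pd(OAc)2 (2 mol%), P(o‑tol)3 (4 mol%), Et3N, DMF, 100 °C
Reagents that add atoms: none
Why: Mizoroki–Heck reaction; syn insertion and syn β‑hydride elimination give the E‑stilbene.

Step 6
Reactants: 9 (E)‑resveratrol tripivalate
Product: 10 (2R,3R)‑2‑[3,5‑bis(pivaloyloxy)phenyl]‑3‑[4‑(pivaloyloxy)phenyl]oxirane
Conditions: D‑fructose‑derived Shi ketone (30 mol%), Oxone, K2CO3, Bu4NHSO4, MeCN/DMM/aq. borate buffer (pH 10.5), 0 °C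
Reagents that add atoms: Oxone (potassium peroxymonosulfate), [K+].[O-]S(=O)(=O)OO
Why: Shi asymmetric epoxidation; the chiral dioxirane epoxidises trans‑stilbenes through the spiro transition state to the (R,R)‑epoxide (typically >95% ee), and the acyloxy groups make this epoxide stable to isolation.

Step 7
Reactants: 5 resorcinol
Product: 11 1,3‑bis(triisopropylsilyloxy)benzene
Conditions: TIPSCl (2.2 equiv), imidazole, DMF, rt → 40 °C
Reagents that add atoms: triisopropylsilyl chloride, CC(C)[Si](Cl)(C(C)C)C(C)C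
Why: Standard silylation; the bulky, weakly nucleophilic silyl ether oxygens keep the ring electron‑rich but disfavour direct O‑alkylation in the key step.

Step 8
Reactants: 11 1,3‑bis(triisopropylsilyloxy)benzene
Product: 13 1‑bromo‑3,5‑bis(triisopropylsilyloxy)benzene, via arylboronate 12 (not isolated)
Conditions: [Ir(cod)OMe]2 (1 mol%), dtbpy (2 mol%), B2pin2 (1.0 equiv), THF, 80 °C; evaporate; then CuBr2 (3 equiv), MeOH/THF/H2O, 80 °C
Reagents that add atoms: copper(II) bromide, Br[Cu]Br; bis(pinacolato)diboron, CC1(C)OB(OC1(C)C)B1OC(C)(C)C(C)(C)O1 (boron only in 12)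
Why: Same sterically controlled meta C–H borylation and Cu(II) bromodeboronation as in step 4.

Step 9
Reactants: 10 (2R,3R)‑epoxide; 13 1‑bromo‑3,5‑bis(triisopropylsilyloxy)benzene (3 equiv)
Product: 15 5‑[(2R,3R)‑4‑bromo‑2‑(4‑pivaloyloxyphenyl)‑6‑(triisopropylsilyloxy)‑2,3‑dihydrobenzofuran‑3‑yl]‑1,3‑phenylene dipivalate, via carbinol 14 (not isolated)
Conditions: TfOH (10 mol%), HFIP, 0 °C, 1 h; then 50 °C
Reagents that add atoms: none
Why: Proposed new method: TfOH/HFIP first opens the epoxide at the 4‑acyloxybenzylic carbon with arene 13 at its position ortho to Br and para to OSi, leaving the carbinol stereocentre of 14 untouched; on warming, the electron‑poor benzylic C–OH can ionise only with anchimeric help from the new 2,4‑bis(silyloxy)aryl group, whose 1,2‑shift through a phenonium ion inverts that carbon (setting C3 as R) and leaves a 4‑acyloxybenzyl cation that the ortho silyl ether oxygen captures trans to the C3 aryl group with loss of TIPS, so the skeletal shift corrects the regiochemistry of the arylation; the closest known chemistry is the TfOH/HFIP Friedel–Crafts arylation of epoxides and phenonium‑mediated dehydrative arylation of 2‑arylethanols (Winstein Ar1‑3 participation).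

Step 10
Reactants: 15 bromodihydrobenzofuran; 4 4‑vinylphenyl pivalate
Product: 16 4‑[(E)‑2‑{(2R,3R)‑3‑[3,5‑bis(pivaloyloxy)phenyl]‑2‑(4‑pivaloyloxyphenyl)‑6‑(triisopropylsilyloxy)‑2,3‑dihydrobenzofuran‑4‑yl}vinyl]phenyl pivalate (protected ε‑viniferin)
Conditions: Pd2(dba)3 (2 mol%), P(t‑Bu)3·HBF4 (8 mol%), Cy2NMe, dioxane, 80 °C
Reagents that add atoms: none
Why: Mizoroki–Heck reaction under Littke–Fu conditions tolerates the ortho‑substituted aryl bromide, gives the E‑stilbene and does not touch the benzylic stereocentres.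

Step 11
Reactants: 16 protected ε‑viniferin
Product: 17 (2S,3S)‑oxirane of 16 (trans epoxide on the former stilbene)
Conditions: L‑fructose‑derived (ent‑)Shi ketone (30 mol%), Oxone, K2CO3, Bu4NHSO4, MeCN/DMM/aq. borate buffer (pH 10.5), 0 °C
Reagents that add atoms: Oxone (potassium peroxymonosulfate), [K+].[O-]S(=O)(=O)OO
Why: Shi asymmetric epoxidation under catalyst control; the enantiomeric ketone delivers the (S,S)‑epoxide of the trans‑stilbene irrespective of the remote ring stereocentres.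

Step 12
Reactants: 17 (S,S)‑epoxide (added slowly); 13 1‑bromo‑3,5‑bis(triisopropylsilyloxy)benzene (5 equiv)
Product: 19 trimer bromide: 5‑[(2R,3R)‑4‑{(2S,3S)‑4‑bromo‑2‑(4‑pivaloyloxyphenyl)‑6‑(triisopropylsilyloxy)‑2,3‑dihydrobenzofuran‑3‑yl}‑2‑(4‑pivaloyloxyphenyl)‑6‑(triisopropylsilyloxy)‑2,3‑dihydrobenzofuran‑3‑yl]‑1,3‑phenylene dipivalate, via carbinol 18 (not isolated)
Conditions: TfOH (10 mol%), HFIP, 0 °C (syringe‑pump addition of 17); then 50 °C
Reagents that add atoms: none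
Why: Proposed new method: second use of the step 9 cascade, in which arylation at the 4‑acyloxybenzylic carbon is followed by aryl‑assisted ionisation of the carbinol (meta‑dioxygenated, non‑stabilising aryl), 1,2‑shift of the bis(silyloxy)aryl group with inversion (C3 becomes S) and trans O‑cyclisation with loss of TIPS; the closest known chemistry is again epoxide Friedel–Crafts arylation and phenonium‑mediated dehydrative substitution in TfOH/HFIP, and any leakage through an open cation would give a separable diastereomer, not the enantiomer.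

Step 13
Reactants: 20 ethynylmagnesium bromide; 2 4‑iodophenyl pivalate
Product: 22 4‑ethynylphenyl pivalate, via ethynylzinc bromide 21 (not isolated)
Conditions: ZnBr2 (1.1 equiv), THF, 0 °C; then 2, Pd(PPh3)4 (3 mol%), rt
Reagents that add atoms: zinc bromide, Br[Zn]Br (zinc only in 21)
Why: Negishi alkynylation; the ester‑tolerant ethynylzinc reagent couples with the aryl iodide to give the terminal alkyne directly.

Step 14
Reactants: 19 trimer bromide; 22 4‑ethynylphenyl pivalate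
Product: 23 diarylalkyne (19 with Br replaced by 2‑(4‑pivaloyloxyphenyl)ethynyl)
Conditions: Pd(PhCN)2Cl2 (3 mol%), P(t‑Bu)3·HBF4 (6 mol%), CuI (2 mol%), i‑Pr2NH, dioxane, rt → 45 °C
Reagents that add atoms: none
Why: Sonogashira coupling under Buchwald–Fu conditions handles hindered aryl bromides near room temperature with an amine base that spares the esters.

Step 15
Reactants: 23 diarylalkyne
Product: 24 penta‑O‑pivaloyl‑di‑O‑TIPS cis‑miyabenol C ((Z)‑stilbene)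
Conditions: H2 (1 atm), Lindlar catalyst (Pd/CaCO3–Pb), quinoline, EtOAc, rt, stopped at 1 equiv H2
Reagents that add atoms: none
Why: Lindlar semi‑hydrogenation adds H2 syn to the alkyne on the poisoned surface to give the Z‑stilbene without hydrogenolysis of the benzylic ethers.

Step 16
Reactants: 24 protected cis‑miyabenol C
Product: 26 cis‑miyabenol C, via pentapivalate diphenol 25 (not isolated)
Conditions: TBAF (2.2 equiv), AcOH (2.2 equiv), THF, 0 °C; then MeOH, K2CO3 (cat.), rt, Ar, dark; AcOH quench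
Reagents that add atoms: none
Why: Buffered fluoride removes the two aryl silyl ethers and base‑catalysed methanolysis then removes the five aryl pivalates under mild, acid‑free conditions that keep the Z‑alkene and the trans‑dihydrobenzofurans intact.

## Compound list

1 | 4‑iodophenol | Oc1ccc(I)cc1 | starting material
2 | 4‑iodophenyl pivalate | CC(C)(C)C(=O)Oc1ccc(I)cc1 | intermediate
3 | potassium vinyltrifluoroborate | [K+].C=C[B-](F)(F)F | starting material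
4 | 4‑vinylphenyl pivalate | CC(C)(C)C(=O)Oc1ccc(C=C)cc1 | intermediate
5 | resorcinol | Oc1cccc(O)c1 | starting material
6 | 1,3‑phenylene dipivalate | CC(C)(C)C(=O)Oc1cccc(OC(=O)C(C)(C)C)c1 | intermediate
7 | 5‑(4,4,5,5‑tetramethyl‑1,3,2‑dioxaborolan‑2‑yl)‑1,3‑phenylene dipivalate | CC(C)(C)C(=O)Oc1cc(OC(=O)C(C)(C)C)cc(B2OC(C)(C)C(C)(C)O2)c1 | intermediate (not isolated)
8 | 5‑bromo‑1,3‑phenylene dipivalate | CC(C)(C)C(=O)Oc1cc(Br)cc(OC(=O)C(C)(C)C)c1 | intermediate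
9 | (E)‑resveratrol tripivalate | CC(C)(C)C(=O)Oc1ccc(/C=C/c2cc(OC(=O)C(C)(C)C)cc(OC(=O)C(C)(C)C)c2)cc1 | intermediate
10 | (2R,3R)‑2‑[3,5‑bis(pivaloyloxy)phenyl]‑3‑[4‑(pivaloyloxy)phenyl]oxirane | CC(C)(C)C(=O)Oc1ccc([C@H]2O[C@@H]2c2cc(OC(=O)C(C)(C)C)cc(OC(=O)C(C)(C)C)c2)cc1 | intermediate
11 | 1,3‑bis(triisopropylsilyloxy)benzene | CC(C)[Si](Oc1cccc(O[Si](C(C)C)(C(C)C)C(C)C)c1)(C(C)C)C(C)C | intermediate
12 | 2‑[3,5‑bis(triisopropylsilyloxy)phenyl]‑4,4,5,5‑tetramethyl‑1,3,2‑dioxaborolane | CC(C)[Si](Oc1cc(O[Si](C(C)C)(C(C)C)C(C)C)cc(B2OC(C)(C)C(C)(C)O2)c1)(C(C)C)C(C)C | intermediate (not isolated)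
13 | 1‑bromo‑3,5‑bis(triisopropylsilyloxy)benzene | CC(C)[Si](Oc1cc(Br)cc(O[Si](C(C)C)(C(C)C)C(C)C)c1)(C(C)C)C(C)C | intermediate
14 | (1S)‑1‑[3,5‑bis(pivaloyloxy)phenyl]‑2‑[2‑bromo‑4,6‑bis(triisopropylsilyloxy)phenyl]‑2‑[4‑(pivaloyloxy)phenyl]ethanol (C2 epimers, both converge) | O[C@@H](C(c1ccc(OC(=O)C(C)(C)C)cc1)c1c(Br)cc(O[Si](C(C)C)(C(C)C)C(C)C)cc1O[Si](C(C)C)(C(C)C)C(C)C)c1cc(OC(=O)C(C)(C)C)cc(OC(=O)C(C)(C)C)c1 | intermediate (not isolated)
15 | 5‑[(2R,3R)‑4‑bromo‑2‑(4‑pivaloyloxyphenyl)‑6‑(triisopropylsilyloxy)‑2,3‑dihydrobenzofuran‑3‑yl]‑1,3‑phenylene dipivalate (trans) | Brc1cc(O[Si](C(C)C)(C(C)C)C(C)C)cc2c1[C@@H](c1cc(OC(=O)C(C)(C)C)cc(OC(=O)C(C)(C)C)c1)[C@H](c1ccc(OC(=O)C(C)(C)C)cc1)O2 | intermediate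
16 | 4‑[(E)‑2‑{(2R,3R)‑3‑[3,5‑bis(pivaloyloxy)phenyl]‑2‑(4‑pivaloyloxyphenyl)‑6‑(triisopropylsilyloxy)‑2,3‑dihydrobenzofuran‑4‑yl}vinyl]phenyl pivalate | CC(C)(C)C(=O)Oc1ccc(/C=C/c2cc(O[Si](C(C)C)(C(C)C)C(C)C)cc3c2[C@@H](c2cc(OC(=O)C(C)(C)C)cc(OC(=O)C(C)(C)C)c2)[C@H](c2ccc(OC(=O)C(C)(C)C)cc2)O3)cc1 | intermediate
17 | (2S,3S)‑2‑(4‑pivaloyloxyphenyl)‑3‑{(2R,3R)‑3‑[3,5‑bis(pivaloyloxy)phenyl]‑2‑(4‑pivaloyloxyphenyl)‑6‑(triisopropylsilyloxy)‑2,3‑dihydrobenzofuran‑4‑yl}oxirane | CC(C)(C)C(=O)Oc1ccc([C@@H]2O[C@H]2c2cc(O[Si](C(C)C)(C(C)C)C(C)C)cc3c2[C@@H](c2cc(OC(=O)C(C)(C)C)cc(OC(=O)C(C)(C)C)c2)[C@H](c2ccc(OC(=O)C(C)(C)C)cc2)O3)cc1 | intermediate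
18 | (1R)‑1‑{(2R,3R)‑3‑[3,5‑bis(pivaloyloxy)phenyl]‑2‑(4‑pivaloyloxyphenyl)‑6‑(triisopropylsilyloxy)‑2,3‑dihydrobenzofuran‑4‑yl}‑2‑[2‑bromo‑4,6‑bis(triisopropylsilyloxy)phenyl]‑2‑(4‑pivaloyloxyphenyl)ethanol (C2 epimers) | O[C@H](C(c1ccc(OC(=O)C(C)(C)C)cc1)c1c(Br)cc(O[Si](C(C)C)(C(C)C)C(C)C)cc1O[Si](C(C)C)(C(C)C)C(C)C)c1cc(O[Si](C(C)C)(C(C)C)C(C)C)cc2c1[C@@H](c1cc(OC(=O)C(C)(C)C)cc(OC(=O)C(C)(C)C)c1)[C@H](c1ccc(OC(=O)C(C)(C)C)cc1)O2 | intermediate (not isolated)
19 | 5‑[(2R,3R)‑4‑{(2S,3S)‑4‑bromo‑2‑(4‑pivaloyloxyphenyl)‑6‑(triisopropylsilyloxy)‑2,3‑dihydrobenzofuran‑3‑yl}‑2‑(4‑pivaloyloxyphenyl)‑6‑(triisopropylsilyloxy)‑2,3‑dihydrobenzofuran‑3‑yl]‑1,3‑phenylene dipivalate | Brc1cc(O[Si](C(C)C)(C(C)C)C(C)C)cc2c1[C@H](c1cc(O[Si](C(C)C)(C(C)C)C(C)C)cc3c1[C@@H](c1cc(OC(=O)C(C)(C)C)cc(OC(=O)C(C)(C)C)c1)[C@H](c1ccc(OC(=O)C(C)(C)C)cc1)O3)[C@@H](c1ccc(OC(=O)C(C)(C)C)cc1)O2 | intermediate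
20 | ethynylmagnesium bromide | C#C[Mg]Br | starting material
21 | ethynylzinc bromide | C#C[Zn]Br | intermediate (not isolated)
22 | 4‑ethynylphenyl pivalate | CC(C)(C)C(=O)Oc1ccc(C#C)cc1 | intermediate
23 | diarylalkyne: 19 with Br replaced by 2‑(4‑pivaloyloxyphenyl)ethynyl | CC(C)(C)C(=O)Oc1ccc(C#Cc2cc(O[Si](C(C)C)(C(C)C)C(C)C)cc3c2[C@H](c2cc(O[Si](C(C)C)(C(C)C)C(C)C)cc4c2[C@@H](c2cc(OC(=O)C(C)(C)C)cc(OC(=O)C(C)(C)C)c2)[C@H](c2ccc(OC(=O)C(C)(C)C)cc2)O4)[C@@H](c2ccc(OC(=O)C(C)(C)C)cc2)O3)cc1 | intermediate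
24 | penta‑O‑pivaloyl‑di‑O‑triisopropylsilyl cis‑miyabenol C ((Z)‑alkene) | CC(C)(C)C(=O)Oc1ccc(/C=C\c2cc(O[Si](C(C)C)(C(C)C)C(C)C)cc3c2[C@H](c2cc(O[Si](C(C)C)(C(C)C)C(C)C)cc4c2[C@@H](c2cc(OC(=O)C(C)(C)C)cc(OC(=O)C(C)(C)C)c2)[C@H](c2ccc(OC(=O)C(C)(C)C)cc2)O4)[C@@H](c2ccc(OC(=O)C(C)(C)C)cc2)O3)cc1 | intermediate
25 | penta‑O‑pivaloyl cis‑miyabenol C (both benzofuran 6‑OH free) | CC(C)(C)C(=O)Oc1ccc(/C=C\c2cc(O)cc3c2[C@H](c2cc(O)cc4c2[C@@H](c2cc(OC(=O)C(C)(C)C)cc(OC(=O)C(C)(C)C)c2)[C@H](c2ccc(OC(=O)C(C)(C)C)cc2)O4)[C@@H](c2ccc(OC(=O)C(C)(C)C)cc2)O3)cc1 | intermediate (not isolated)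
26 | cis‑miyabenol C | Oc1ccc(/C=C\c2cc(O)cc3c2[C@H](c2cc(O)cc4c2[C@@H](c2cc(O)cc(O)c2)[C@H](c2ccc(O)cc2)O4)[C@@H](c2ccc(O)cc2)O3)cc1 | target

## Step count and risks

Total steps: 16. Longest linear sequence: 11 (steps 3, 4, 5, 6, 9, 10, 11, 12, 14, 15, 16, from resorcinol).

Steps most likely to fail:

**Step 9 (proposed new cascade).** The risks are direct O‑alkylation at the carbinol carbon (regioisomeric dihydrobenzofuran), Meinwald rearrangement of 10 before arylation, and elimination to triarylethylenes. The fallback uses known reactions only, forms the C–O bond first and needs no skeletal shift. It sets out from 13 and 10. Mono‑desilylation of 13 (TBAF 1.0 equiv, THF, −78 °C) gives 3‑bromo‑5‑(triisopropylsilyloxy)phenol F1. Its caesium phenoxide opens epoxide 10 at the 4‑acyloxybenzylic carbon with inversion (Cs2CO3, MeCN, 60 °C) to give (1R,2S)‑2‑[3‑bromo‑5‑(triisopropylsilyloxy)phenoxy]‑1‑[3,5‑bis(pivaloyloxy)phenyl]‑2‑(4‑pivaloyloxyphenyl)ethanol F2. Intramolecular Friedel–Crafts cyclodehydration (TfOH cat., HFIP, 40 °C) closes the ring para to the silyloxy group with inversion at the carbinol carbon. The two inversions give the trans‑(2R,3R) product, and the sequence comes back to the route at 15.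

**Step 12 (second use of the cascade on a complex epoxide).** The added risks are intermolecular alkylation of the electron‑rich benzofuran ring of 17 or 19 and steric congestion in the aryl shift. The fallback sets out from 17 and uses 3‑bromo‑5‑(triisopropylsilyloxy)phenol F1 again. Phenoxide opening of 17 at the 4‑acyloxybenzylic carbon (Cs2CO3, MeCN, 60 °C) gives the (1S,2R)‑β‑aryloxy alcohol F3. The same acid‑mediated intramolecular Friedel–Crafts cyclodehydration then forms the second dihydrobenzofuran, and the sequence comes back to the route at 19.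

**Step 15 (Lindlar semi‑hydrogenation of a hindered, late‑stage diarylalkyne).** The risks are over‑reduction and Z→E isomerisation. The fallback replaces alkyne reduction by a stereoretentive cross‑coupling. It sets out from 19 and 22. Rh‑catalysed trans‑hydroboration of 22 (HBpin, [Rh(cod)Cl]2, P(i‑Pr)3, Et3N, cyclohexane) gives 4‑[(Z)‑2‑(4,4,5,5‑tetramethyl‑1,3,2‑dioxaborolan‑2‑yl)vinyl]phenyl pivalate F4. Suzuki–Miyaura coupling of F4 with 19 (Pd(OAc)2/SPhos, K3PO4, THF/H2O, 40 °C) installs the Z‑styryl group directly and comes back to the route at 24, bypassing 23.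

## Further compounds

F1 | step 9 | 3‑bromo‑5‑(triisopropylsilyloxy)phenol | Oc1cc(Br)cc(O[Si](C(C)C)(C(C)C)C(C)C)c1
F2 | step 9 | (1R,2S)‑2‑[3‑bromo‑5‑(triisopropylsilyloxy)phenoxy]‑1‑[3,5‑bis(pivaloyloxy)phenyl]‑2‑(4‑pivaloyloxyphenyl)ethanol | O[C@H](c1cc(OC(=O)C(C)(C)C)cc(OC(=O)C(C)(C)C)c1)[C@H](c1ccc(OC(=O)C(C)(C)C)cc1)Oc1cc(Br)cc(O[Si](C(C)C)(C(C)C)C(C)C)c1
F3 | step 12 | (1S,2R)‑2‑[3‑bromo‑5‑(triisopropylsilyloxy)phenoxy]‑1‑{(2R,3R)‑3‑[3,5‑bis(pivaloyloxy)phenyl]‑2‑(4‑pivaloyloxyphenyl)‑6‑(triisopropylsilyloxy)‑2,3‑dihydrobenzofuran‑4‑yl}‑2‑(4‑pivaloyloxyphenyl)ethanol | O[C@@H](c1cc(O[Si](C(C)C)(C(C)C)C(C)C)cc2c1[C@@H](c1cc(OC(=O)C(C)(C)C)cc(OC(=O)C(C)(C)C)c1)[C@H](c1ccc(OC(=O)C(C)(C)C)cc1)O2)[C@@H](c1ccc(OC(=O)C(C)(C)C)cc1)Oc1cc(Br)cc(O[Si](C(C)C)(C(C)C)C(C)C)c1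
F4 | step 15 | 4‑[(Z)‑2‑(4,4,5,5‑tetramethyl‑1,3,2‑dioxaborolan‑2‑yl)vinyl]phenyl pivalate | CC(C)(C)C(=O)Oc1ccc(/C=C\B2OC(C)(C)C(C)(C)O2)cc1
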